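**Retrosynthetic overview**

- The plan rests on the top flavan unit. Its C4 carries C6 of the middle unit and sits on C4a, next to the carbon bearing the ring oxygen O1, so C4 is the methide carbon of an ortho-quinone methide. Its C3, with the oxygen that later carries the gallate, is the α-carbon of an α-oxy aldehyde whose carbonyl carbon is C2.
- Disconnections, last to first: the two gallate esters; top O1–C2 (Mitsunobu) and top C2–aryl (Grignard on a lactol); top C3–C4 plus the O1–C2 hemiacetal (enamine addition to the quinone methide); methide carbon–top ring A (aryllithium plus a formyl group on middle C6); middle C4–bottom C8 (cationic flavan coupling).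
- Ring order: the pyran rings of the middle (epicatechin) and bottom (catechin) units come from the natural flavanols and are joined first. The top pyran ring is then built, as a lactol in step 12, opened in step 13 and closed again as the 2-aryl chroman in step 14. Bromine on middle C8 and bottom C6 blocks every other arene position.

Key step: step 12

Remark on the chemistry: the benzyl ethers 13, 21 and 26 are taken as purchased in place of phloroglucinol, catechol and gallic acid; the C4 epimers of 5, the carbinol epimers of 16 and the anomers of 20 converge, so these centres are drawn arbitrarily or left open.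

**Route**

Step 1
Reactants: 1 (−)-epicatechin
Product: 2 5,7,3',4'-tetra-O-benzyl-(−)-epicatechin
Conditions: BnBr (4.4 equiv), K2CO3, DMF, 0 °C → rt
Reagents that add atoms: benzyl bromide, BrCc1ccccc1
Why: Williamson etherification of the four phenols; carbonate does not deprotonate the secondary 3-OH, which stays free, and no stereocentre is touched.

Step 2
Reactants: 2 5,7,3',4'-tetra-O-benzyl-(−)-epicatechin
Product: 3 8-bromo-5,7,3',4'-tetra-O-benzylepicatechin
Conditions: NBS (1.0 equiv), CH2Cl2, −78 °C → rt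
Reagents that add atoms: N-bromosuccinimide, O=C1CCC(=O)N1Br
Why: electrophilic aromatic bromination of ring A, which in 5,7-di-O-benzyl flavans should take place at C8 and not at C6 between the two benzyloxy groups.

Step 3
Reactants: 3 8-bromo-5,7,3',4'-tetra-O-benzylepicatechin
Product: 4 8-bromo-3-O-(tert-butyldimethylsilyl)-5,7,3',4'-tetra-O-benzylepicatechin
Conditions: TBSCl, imidazole, DMF, rt → 40 °C
Reagents that add atoms: tert-butyldimethylsilyl chloride, CC(C)(C)[Si](C)(C)Cl
Why: silylation of the secondary alcohol gives an ether that should withstand the Lewis acid, organolithium, Grignard and Mitsunobu steps and that is removed by fluoride without touching benzyl ethers.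

Step 4
Reactants: 4 8-bromo-3-O-(tert-butyldimethylsilyl)-5,7,3',4'-tetra-O-benzylepicatechin
Product: 5 4β-(2-ethoxyethoxy) derivative of 4 (3,4-trans)
Conditions: DDQ (2 equiv), 2-ethoxyethanol (5 equiv), CH2Cl2, rt
Reagents that add atoms: 2-ethoxyethanol, OCCOCC
Why: DDQ benzylic oxidation, in which hydride abstraction from C4 gives a cation stabilised by the ring A oxygens and the alcohol traps it trans to the 3-silyloxy group; the new C4 centre is ionised again in step 7, so its configuration is of no consequence.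

Step 5
Reactants: 6 (+)-catechin
Product: 7 5,7,3',4'-tetra-O-benzyl-(+)-catechin
Conditions: BnBr (4.4 equiv), K2CO3, DMF, 0 °C → rt
Reagents that add atoms: benzyl bromide, BrCc1ccccc1
Why: Williamson etherification of the phenols under carbonate, which is too weak a base to open the pyran ring or epimerise C2.

Step 6
Reactants: 7 5,7,3',4'-tetra-O-benzyl-(+)-catechin
Product: 8 3,5,7,3',4'-penta-O-benzyl-(+)-catechin
Conditions: NaH, BnBr, Bu4NI (cat.), DMF, 0 °C → rt
Reagents that add atoms: benzyl bromide, BrCc1ccccc1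
Why: Williamson etherification of the 3-alkoxide marks the bottom 3-oxygen with a group that stays through the desilylation and galloylation and falls only in the final hydrogenolysis.

Step 7
Reactants: 5 4β-(2-ethoxyethoxy) bromo electrophile; 8 3,5,7,3',4'-penta-O-benzyl-(+)-catechin
Product: 9 bromo-capped dimer [8-bromo-3-O-TBS-tetra-O-benzylepicatechin]-(4β→8)-[penta-O-benzylcatechin]
Conditions: 8 (3 equiv), TMSOTf (0.3 equiv), CH2Cl2, −78 → −40 °C; Et3N quench
Reagents that add atoms: none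
Why: Lewis acid ionisation of the C4 ether and Friedel–Crafts alkylation of C8 of 8, the most nucleophilic carbon of a 5,7-dibenzyloxy flavan; attack trans to the bulky 3-silyloxy group should set middle C4 as 4β, while the C8 bromine and the excess of 8 suppress self-condensation and over-reaction.

Step 8
Reactants: 9 bromo-capped dimer
Product: 10 dibromo dimer (Br on middle C8 and bottom C6)
Conditions: NBS (1.05 equiv), CH2Cl2, −78 → −20 °C
Reagents that add atoms: N-bromosuccinimide, O=C1CCC(=O)N1Br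
Why: electrophilic aromatic bromination should go to bottom C6, the free carbon of the ring A that carries no halogen, because the middle ring A is deactivated by its C8 bromine.

Step 9
Reactants: 10 dibromo dimer
Product: 12 dimer aldehyde (formyl on middle C6), via aryl iminium chloride 11 (not isolated)
Conditions: POCl3 (5 equiv), DMF, ClCH2CH2Cl, 0 → 60 °C; then aq NaOAc, rt
Reagents that add atoms: N,N-dimethylformamide, CN(C)C=O; water, O
Why: Vilsmeier–Haack formylation at middle C6, the only unsubstituted carbon on a phloroglucinol-type ring (ortho to two benzyloxy groups, para to O1), the catechol-type rings B being far less reactive; hydrolysis of iminium 11 gives the aldehyde and fixes the later 4→6 link by construction.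

Step 10
Reactants: 13 3,5-bis(benzyloxy)phenol
Product: 14 2-bromo-3,5-bis(benzyloxy)phenol
Conditions: NBS (1.0 equiv), i-Pr2NH (10 mol %), CH2Cl2, −78 → 0 °C
Reagents that add atoms: N-bromosuccinimide, O=C1CCC(=O)N1Br
Why: amine-mediated ortho-bromination of a phenol, in which the N-bromoamine hydrogen-bonded to the hydroxyl delivers bromine to the ortho carbon, which is also less hindered than the carbon between the two benzyl ethers; any 4-bromo isomer would be removed by chromatography.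

Step 11
Reactants: 14 2-bromo-3,5-bis(benzyloxy)phenol; 12 dimer aldehyde
Product: 16 benzhydrol on middle C6 (either carbinol epimer), via lithium 3,5-bis(benzyloxy)-2-lithiophenoxide 15 (not isolated)
Conditions: 14 (3.0 equiv), n-BuLi (5.9 equiv), THF, −78 °C; then 12, −78 → −30 °C; aq NH4Cl; Et3N-buffered SiO2
Reagents that add atoms: none
Why: deprotonation followed by bromine–lithium exchange gives the aryllithium phenoxide, whose 1,2-addition to the aldehyde gives the free ortho-hydroxybenzhydrol with no phenol protecting group to remove; the carbinol centre is uncontrolled and becomes sp2 in step 12.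

Step 12
Reactants: 16 benzhydrol on middle C6; 17 (tert-butyldimethylsilyloxy)acetaldehyde
Product: 20 top-unit lactol (3R, 3,4-trans, either anomer), via ortho-quinone methide 18 (not isolated), via open-chain hydroxy aldehyde 19 (not isolated)
Conditions: 17 (3 equiv), (S)-α,α-diphenylprolinol trimethylsilyl ether (20 mol %), PhCO2H (20 mol %), CH2Cl2, 0 °C → rt
Reagents that add atoms: none
Why: The weak acid should dehydrate benzhydrol 16 to ortho-quinone methide 18, stabilised by the alkoxy groups of both flanking rings, while the amine and 17 form an E-enamine whose carbon adds to the methide carbon to make the C3–C4 bond; hydrolysis of the resulting iminium frees the catalyst and hydroxy aldehyde 19. The closest known reaction is the diarylprolinol silyl ether catalysed conjugate addition of aldehydes to ortho-quinone methides formed in situ from ortho-hydroxybenzhydrols, which delivers trans-3,4-disubstituted chroman-2-ols. The single new ring, the pyran ring of the top unit, closes when the phenol oxygen O1 adds to the aldehyde carbon C2 of 19 (6-exo-trig hemiacetalisation), reversibly and without control at C2, which is not needed. C3 is set by the catalyst: the CPh2OSiMe3 arm of the (S)-pyrrolidine blocks one enamine face, so the methide is taken up on the other and the silyloxy-bearing carbon should become R, the epicatechin configuration. C4 follows from the open synclinal transition state usual for enamine conjugate additions (syn adduct, hence 3,4-trans in the ring), which places the middle-unit aryl group 4β. The step needs reagent control over the resident stereocentres and bond formation with the enamine only: the nearest stereocentre of the dimer lies four bonds from the methide carbon whereas the catalyst acts at the bond being formed, and the bromine atoms on middle C8 and bottom C6 leave no nucleophilic arene carbon in the dimer part to intercept the methide.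

Step 13
Reactants: 20 top-unit lactol; 21 4-bromo-1,2-bis(benzyloxy)benzene
Product: 23 ring-opened phenol with 1,2-anti (2S,3R) aryl carbinol, via 3,4-bis(benzyloxy)phenylmagnesium bromide 22 (not isolated)
Conditions: 21, Mg, THF, rt; then 20 (5 equiv of 22 per 20), THF, −78 → 0 °C; aq NH4Cl
Reagents that add atoms: none
Why: the first equivalent of 22 deprotonates the lactol, which opens to the magnesium phenoxide of hydroxy aldehyde 19, and a second equivalent adds to the aldehyde (Grignard 1,2-addition) anti to the α-silyloxy group through a non-chelated transition state, since the bulky silyl ether binds magnesium poorly, so the 1,2-anti (2S) carbinol should predominate.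

Step 14
Reactants: 23 ring-opened phenol with 1,2-anti aryl carbinol
Product: 24 protected trimer with both 3-oxygens silylated (top unit 2R,3R,4β)
Conditions: PPh3, DIAD, toluene, 0 °C → rt
Reagents that add atoms: none
Why: intramolecular Mitsunobu etherification, in which the phenol (the only acidic OH) displaces the oxyphosphonium of the only free alcohol in a 6-exo-tet SN2 step, so C2 is inverted from S to R and the 2,3-cis-3,4-trans top flavan ring should result.

Step 15
Reactants: 24 protected trimer with both 3-oxygens silylated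
Product: 25 trimer diol (free 3-OH on top and middle units)
Conditions: TBAF (6 equiv), THF, rt → 50 °C
Reagents that add atoms: none
Why: fluoride-induced desilylation frees exactly the two hydroxyl groups that are galloylated in the target, while the bottom 3-O-benzyl ether, the aryl benzyl ethers and the aryl bromides are inert to fluoride.

Step 16
Reactants: 25 trimer diol; 26 3,4,5-tris(benzyloxy)benzoic acid
Product: 27 perbenzylated dibromo trimer 3,3'-di-O-gallate
Conditions: 26 (6 equiv), DCC (6 equiv), DMAP (2 equiv), CH2Cl2, rt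
Reagents that add atoms: none
Why: Steglich esterification through the acylpyridinium acylates both hindered secondary alcohols without touching their configuration, the bottom 3-oxygen being masked as its benzyl ether.

Step 17
Reactants: 27 perbenzylated dibromo trimer 3,3'-di-O-gallate
Product: 28 CNP0112921.1
Conditions: H2 (1 atm), Pd(OH)2/C, Et3N (2.2 equiv), THF/MeOH/H2O, rt; filtration under argon
Reagents that add atoms: none
Why: catalytic hydrogenolysis should cleave the nineteen benzyl ethers and both aryl C–Br bonds in one operation, the amine taking up HBr so that the acid-labile interflavan bonds and the gallate esters are spared; the flavan C2–O1 and C4–aryl bonds and all stereocentres are not affected.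

**Compound list**

1 | (−)-epicatechin, (2R,3R) | O[C@@H]1Cc2c(O)cc(O)cc2O[C@@H]1c1ccc(O)c(O)c1 | starting material
2 | 5,7,3',4'-tetra-O-benzyl-(−)-epicatechin | O[C@@H]1Cc2c(OCc9ccccc9)cc(OCc9ccccc9)cc2O[C@@H]1c1ccc(OCc9ccccc9)c(OCc9ccccc9)c1 | intermediate
3 | 8-bromo-5,7,3',4'-tetra-O-benzylepicatechin | O[C@@H]1Cc2c(OCc9ccccc9)cc(OCc9ccccc9)c(Br)c2O[C@@H]1c1ccc(OCc9ccccc9)c(OCc9ccccc9)c1 | intermediate
4 | 8-bromo-3-O-(tert-butyldimethylsilyl)-5,7,3',4'-tetra-O-benzylepicatechin | CC(C)(C)[Si](C)(C)O[C@@H]1Cc2c(OCc9ccccc9)cc(OCc9ccccc9)c(Br)c2O[C@@H]1c1ccc(OCc9ccccc9)c(OCc9ccccc9)c1 | intermediate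
5 | 4β-(2-ethoxyethoxy) derivative of 4 (3,4-trans) | CC(C)(C)[Si](C)(C)O[C@@H]1[C@@H](OCCOCC)c2c(OCc9ccccc9)cc(OCc9ccccc9)c(Br)c2O[C@@H]1c1ccc(OCc9ccccc9)c(OCc9ccccc9)c1 | intermediate
6 | (+)-catechin, (2R,3S) | O[C@H]1Cc2c(O)cc(O)cc2O[C@@H]1c1ccc(O)c(O)c1 | starting material
7 | 5,7,3',4'-tetra-O-benzyl-(+)-catechin | O[C@H]1Cc2c(OCc9ccccc9)cc(OCc9ccccc9)cc2O[C@@H]1c1ccc(OCc9ccccc9)c(OCc9ccccc9)c1 | intermediate
8 | 3,5,7,3',4'-penta-O-benzyl-(+)-catechin | O(Cc9ccccc9)[C@H]1Cc2c(OCc9ccccc9)cc(OCc9ccccc9)cc2O[C@@H]1c1ccc(OCc9ccccc9)c(OCc9ccccc9)c1 | intermediate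
9 | bromo-capped dimer, [8-bromo-3-O-TBS-tetra-O-benzylepicatechin]-(4β→8)-[penta-O-benzylcatechin] | c2c(OCc9ccccc9)c(Br)c3c(c2OCc9ccccc9)[C@H](c2c(OCc9ccccc9)cc(OCc9ccccc9)c4c2O[C@H](c2ccc(OCc9ccccc9)c(OCc9ccccc9)c2)[C@@H](OCc9ccccc9)C4)[C@@H](O[Si](C)(C)C(C)(C)C)[C@@H](c2ccc(OCc9ccccc9)c(OCc9ccccc9)c2)O3 | intermediate
10 | dibromo dimer (9 with Br also on C6 of the catechin unit) | c2c(OCc9ccccc9)c(Br)c3c(c2OCc9ccccc9)[C@H](c2c(OCc9ccccc9)c(Br)c(OCc9ccccc9)c4c2O[C@H](c2ccc(OCc9ccccc9)c(OCc9ccccc9)c2)[C@@H](OCc9ccccc9)C4)[C@@H](O[Si](C)(C)C(C)(C)C)[C@@H](c2ccc(OCc9ccccc9)c(OCc9ccccc9)c2)O3 | intermediate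
11 | aryl iminium chloride (Me2N+=CH on middle C6 of 10) | [Cl-].C[N+](C)=Cc2c(OCc9ccccc9)c(Br)c3c(c2OCc9ccccc9)[C@H](c2c(OCc9ccccc9)c(Br)c(OCc9ccccc9)c4c2O[C@H](c2ccc(OCc9ccccc9)c(OCc9ccccc9)c2)[C@@H](OCc9ccccc9)C4)[C@@H](O[Si](C)(C)C(C)(C)C)[C@@H](c2ccc(OCc9ccccc9)c(OCc9ccccc9)c2)O3 | intermediate
12 | dimer aldehyde (formyl on middle C6 of 10) | O=Cc2c(OCc9ccccc9)c(Br)c3c(c2OCc9ccccc9)[C@H](c2c(OCc9ccccc9)c(Br)c(OCc9ccccc9)c4c2O[C@H](c2ccc(OCc9ccccc9)c(OCc9ccccc9)c2)[C@@H](OCc9ccccc9)C4)[C@@H](O[Si](C)(C)C(C)(C)C)[C@@H](c2ccc(OCc9ccccc9)c(OCc9ccccc9)c2)O3 | intermediate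
13 | 3,5-bis(benzyloxy)phenol | Oc1cc(OCc9ccccc9)cc(OCc9ccccc9)c1 | starting material
14 | 2-bromo-3,5-bis(benzyloxy)phenol | Oc1cc(OCc9ccccc9)cc(OCc9ccccc9)c1Br | intermediate
15 | lithium 3,5-bis(benzyloxy)-2-lithiophenoxide | [Li]Oc1cc(OCc9ccccc9)cc(OCc9ccccc9)c1[Li] | intermediate
16 | benzhydrol: [2-hydroxy-4,6-bis(benzyloxy)phenyl](dimer-C6-yl)methanol, either carbinol epimer | OC(c1c(O)cc(OCc9ccccc9)cc1OCc9ccccc9)c2c(OCc9ccccc9)c(Br)c3c(c2OCc9ccccc9)[C@H](c2c(OCc9ccccc9)c(Br)c(OCc9ccccc9)c4c2O[C@H](c2ccc(OCc9ccccc9)c(OCc9ccccc9)c2)[C@@H](OCc9ccccc9)C4)[C@@H](O[Si](C)(C)C(C)(C)C)[C@@H](c2ccc(OCc9ccccc9)c(OCc9ccccc9)c2)O3 | intermediate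
17 | (tert-butyldimethylsilyloxy)acetaldehyde | O=CCO[Si](C)(C)C(C)(C)C | starting material
18 | ortho-quinone methide (3,5-bis(benzyloxy)-6-(arylmethylidene)cyclohexa-2,4-dienone, aryl = dimer C6) | O=C1C=C(OCc9ccccc9)C=C(OCc9ccccc9)C1=Cc2c(OCc9ccccc9)c(Br)c3c(c2OCc9ccccc9)[C@H](c2c(OCc9ccccc9)c(Br)c(OCc9ccccc9)c4c2O[C@H](c2ccc(OCc9ccccc9)c(OCc9ccccc9)c2)[C@@H](OCc9ccccc9)C4)[C@@H](O[Si](C)(C)C(C)(C)C)[C@@H](c2ccc(OCc9ccccc9)c(OCc9ccccc9)c2)O3 | intermediate
19 | open-chain hydroxy aldehyde, (2R)-2-silyloxy-3-(2-hydroxy-4,6-bis(benzyloxy)phenyl)-3-(dimer-C6-yl)propanal, syn adduct | CC(C)(C)[Si](C)(C)O[C@@H](C=O)[C@@H](c2c(OCc9ccccc9)c(Br)c3c(c2OCc9ccccc9)[C@H](c2c(OCc9ccccc9)c(Br)c(OCc9ccccc9)c4c2O[C@H](c2ccc(OCc9ccccc9)c(OCc9ccccc9)c2)[C@@H](OCc9ccccc9)C4)[C@@H](O[Si](C)(C)C(C)(C)C)[C@@H](c2ccc(OCc9ccccc9)c(OCc9ccccc9)c2)O3)c2c(OCc9ccccc9)cc(OCc9ccccc9)cc2O | intermediate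
20 | top-unit lactol: (3R)-3-silyloxy-4β-(dimer-C6-yl)-5,7-bis(benzyloxy)chroman-2-ol, 3,4-trans, either anomer | CC(C)(C)[Si](C)(C)O[C@@H]1[C@@H](c2c(OCc9ccccc9)c(Br)c3c(c2OCc9ccccc9)[C@H](c2c(OCc9ccccc9)c(Br)c(OCc9ccccc9)c4c2O[C@H](c2ccc(OCc9ccccc9)c(OCc9ccccc9)c2)[C@@H](OCc9ccccc9)C4)[C@@H](O[Si](C)(C)C(C)(C)C)[C@@H](c2ccc(OCc9ccccc9)c(OCc9ccccc9)c2)O3)c2c(OCc9ccccc9)cc(OCc9ccccc9)cc2OC1O | intermediate
21 | 4-bromo-1,2-bis(benzyloxy)benzene | Brc1ccc(OCc9ccccc9)c(OCc9ccccc9)c1 | starting material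
22 | 3,4-bis(benzyloxy)phenylmagnesium bromide | Br[Mg]c1ccc(OCc9ccccc9)c(OCc9ccccc9)c1 | intermediate
23 | ring-opened phenol: (1S,2R)-1-[3,4-bis(benzyloxy)phenyl]-2-silyloxy-3,3-diaryl-propan-1-ol, 1,2-anti | CC(C)(C)[Si](C)(C)O[C@@H]([C@@H](O)c1ccc(OCc9ccccc9)c(OCc9ccccc9)c1)[C@@H](c2c(OCc9ccccc9)c(Br)c3c(c2OCc9ccccc9)[C@H](c2c(OCc9ccccc9)c(Br)c(OCc9ccccc9)c4c2O[C@H](c2ccc(OCc9ccccc9)c(OCc9ccccc9)c2)[C@@H](OCc9ccccc9)C4)[C@@H](O[Si](C)(C)C(C)(C)C)[C@@H](c2ccc(OCc9ccccc9)c(OCc9ccccc9)c2)O3)c2c(OCc9ccccc9)cc(OCc9ccccc9)cc2O | intermediate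
24 | protected trimer, top and middle 3-O-TBS, top unit (2R,3R,4β) | CC(C)(C)[Si](C)(C)O[C@@H]1[C@@H](c2c(OCc9ccccc9)c(Br)c3c(c2OCc9ccccc9)[C@H](c2c(OCc9ccccc9)c(Br)c(OCc9ccccc9)c4c2O[C@H](c2ccc(OCc9ccccc9)c(OCc9ccccc9)c2)[C@@H](OCc9ccccc9)C4)[C@@H](O[Si](C)(C)C(C)(C)C)[C@@H](c2ccc(OCc9ccccc9)c(OCc9ccccc9)c2)O3)c2c(OCc9ccccc9)cc(OCc9ccccc9)cc2O[C@@H]1c1ccc(OCc9ccccc9)c(OCc9ccccc9)c1 | intermediate
25 | trimer diol (free 3-OH on top and middle units) | O[C@@H]1[C@@H](c2c(OCc9ccccc9)c(Br)c3c(c2OCc9ccccc9)[C@H](c2c(OCc9ccccc9)c(Br)c(OCc9ccccc9)c4c2O[C@H](c2ccc(OCc9ccccc9)c(OCc9ccccc9)c2)[C@@H](OCc9ccccc9)C4)[C@@H](O)[C@@H](c2ccc(OCc9ccccc9)c(OCc9ccccc9)c2)O3)c2c(OCc9ccccc9)cc(OCc9ccccc9)cc2O[C@@H]1c1ccc(OCc9ccccc9)c(OCc9ccccc9)c1 | intermediate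
26 | 3,4,5-tris(benzyloxy)benzoic acid | OC(=O)c1cc(OCc9ccccc9)c(OCc9ccccc9)c(OCc9ccccc9)c1 | starting material
27 | perbenzylated dibromo trimer 3,3'-di-O-gallate | O=C(O[C@@H]1[C@@H](c2c(OCc9ccccc9)c(Br)c3c(c2OCc9ccccc9)[C@H](c2c(OCc9ccccc9)c(Br)c(OCc9ccccc9)c4c2O[C@H](c2ccc(OCc9ccccc9)c(OCc9ccccc9)c2)[C@@H](OCc9ccccc9)C4)[C@@H](OC(=O)c2cc(OCc9ccccc9)c(OCc9ccccc9)c(OCc9ccccc9)c2)[C@@H](c2ccc(OCc9ccccc9)c(OCc9ccccc9)c2)O3)c2c(OCc9ccccc9)cc(OCc9ccccc9)cc2O[C@@H]1c1ccc(OCc9ccccc9)c(OCc9ccccc9)c1)c1cc(OCc9ccccc9)c(OCc9ccccc9)c(OCc9ccccc9)c1 | intermediate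
28 | CNP0112921.1 | O=C(O[C@@H]1[C@@H](c2c(O)cc3c(c2O)[C@H](c2c(O)cc(O)c4c2O[C@H](c2ccc(O)c(O)c2)[C@@H](O)C4)[C@@H](OC(=O)c2cc(O)c(O)c(O)c2)[C@@H](c2ccc(O)c(O)c2)O3)c2c(O)cc(O)cc2O[C@@H]1c1ccc(O)c(O)c1)c1cc(O)c(O)c(O)c1 | target

**Step count and risks**

Total step count: 17. Longest linear sequence: 14 steps (steps 1–4, 7–9 and 11–17, from (−)-epicatechin).

Steps most likely to fail:

1. Step 12. The tetra-ortho-substituted methide may be twisted and behave as a free benzhydryl cation, so that facial selectivity at C4 is poor, or it may be intercepted by the electron-rich top ring of a second molecule faster than by the enamine. The fallback moves the chirality from the nucleophile to the acid and sets out from benzhydrol 16. Methyl (tert-butyldimethylsilyloxy)acetate would be converted with LiN(i-Pr)2 and TMSCl into the silyl ketene acetal F1. A chiral 3,3'-diaryl-BINOL hydrogen phosphate, its enantiomer chosen by trial, would ionise 16 to the ion-paired methide, and Mukaiyama–Michael addition of the ketene acetal should give the methyl ester adduct F2. Lactonisation with loss of methanol (cat. TsOH, then DBU to bring the enolisable C3 to the more stable trans arrangement) should give the trans-3-silyloxy-4-aryl dihydrocoumarin F3. Reduction with i-Bu2AlH at −78 °C returns to lactol 20.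

2. Step 9. Formylation at a carbon flanked by two benzyloxy groups on a bromine-deactivated ring may be too slow, so that acid-induced cleavage of the interflavan bond or loss of the silyl ether by the chloroiminium/HCl medium takes over. The fallback replaces electrophilic formylation by halogen–metal exchange and sets out from dibromo dimer 10. NIS in CH2Cl2 should iodinate the same carbon to give the middle-C6 aryl iodide F4. i-PrMgCl·LiCl in THF at −20 → 0 °C should exchange iodine only, the electron-rich aryl bromides being inert, and a DMF quench returns to aldehyde 12.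

3. Step 14. The oxyphosphonium of the electron-rich, crowded benzylic carbinol may ionise before the phenol attacks, which would erode the inversion at C2 or lead to elimination toward C3. The fallback uses acyloxonium activation and sets out from 23. TBAF would remove both silyl groups to give the tetraol F5. Triethyl orthoformate with cat. PPTS in ClCH2CH2Cl (rt → 60 °C) should form the cyclic orthoformate of the 1,2-diol, whose dioxolanylium ion is opened at the benzylic carbon by the phenol with inversion, giving the 2,3-cis chroman 3-O-formate F6. K2CO3 in MeOH removes the formyl group and returns to diol 25, so that step 15 is no longer needed.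

**Further compounds**

F1 | step 12 | 2-(tert-butyldimethylsilyloxy)-1-methoxy-1-(trimethylsilyloxy)ethene | COC(O[Si](C)(C)C)=CO[Si](C)(C)C(C)(C)C
F2 | step 12 | methyl (2R)-2-silyloxy-3-(2-hydroxy-4,6-bis(benzyloxy)phenyl)-3-(dimer-C6-yl)propanoate | CC(C)(C)[Si](C)(C)O[C@@H](C(=O)OC)[C@@H](c2c(OCc9ccccc9)c(Br)c3c(c2OCc9ccccc9)[C@H](c2c(OCc9ccccc9)c(Br)c(OCc9ccccc9)c4c2O[C@H](c2ccc(OCc9ccccc9)c(OCc9ccccc9)c2)[C@@H](OCc9ccccc9)C4)[C@@H](O[Si](C)(C)C(C)(C)C)[C@@H](c2ccc(OCc9ccccc9)c(OCc9ccccc9)c2)O3)c2c(OCc9ccccc9)cc(OCc9ccccc9)cc2O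
F3 | step 12 | trans-3-silyloxy-4-(dimer-C6-yl)-5,7-bis(benzyloxy)chroman-2-one | CC(C)(C)[Si](C)(C)O[C@@H]1[C@@H](c2c(OCc9ccccc9)c(Br)c3c(c2OCc9ccccc9)[C@H](c2c(OCc9ccccc9)c(Br)c(OCc9ccccc9)c4c2O[C@H](c2ccc(OCc9ccccc9)c(OCc9ccccc9)c2)[C@@H](OCc9ccccc9)C4)[C@@H](O[Si](C)(C)C(C)(C)C)[C@@H](c2ccc(OCc9ccccc9)c(OCc9ccccc9)c2)O3)c2c(OCc9ccccc9)cc(OCc9ccccc9)cc2OC1=O
F4 | step 9 | middle-C6 aryl iodide of dibromo dimer 10 | Ic2c(OCc9ccccc9)c(Br)c3c(c2OCc9ccccc9)[C@H](c2c(OCc9ccccc9)c(Br)c(OCc9ccccc9)c4c2O[C@H](c2ccc(OCc9ccccc9)c(OCc9ccccc9)c2)[C@@H](OCc9ccccc9)C4)[C@@H](O[Si](C)(C)C(C)(C)C)[C@@H](c2ccc(OCc9ccccc9)c(OCc9ccccc9)c2)O3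
F5 | step 14 | tetraol (23 without both silyl groups) | O[C@@H]([C@@H](O)c1ccc(OCc9ccccc9)c(OCc9ccccc9)c1)[C@@H](c2c(OCc9ccccc9)c(Br)c3c(c2OCc9ccccc9)[C@H](c2c(OCc9ccccc9)c(Br)c(OCc9ccccc9)c4c2O[C@H](c2ccc(OCc9ccccc9)c(OCc9ccccc9)c2)[C@@H](OCc9ccccc9)C4)[C@@H](O)[C@@H](c2ccc(OCc9ccccc9)c(OCc9ccccc9)c2)O3)c2c(OCc9ccccc9)cc(OCc9ccccc9)cc2O
F6 | step 14 | top-unit 3-O-formate of diol 25 | O=CO[C@@H]1[C@@H](c2c(OCc9ccccc9)c(Br)c3c(c2OCc9ccccc9)[C@H](c2c(OCc9ccccc9)c(Br)c(OCc9ccccc9)c4c2O[C@H](c2ccc(OCc9ccccc9)c(OCc9ccccc9)c2)[C@@H](OCc9ccccc9)C4)[C@@H](O)[C@@H](c2ccc(OCc9ccccc9)c(OCc9ccccc9)c2)O3)c2c(OCc9ccccc9)cc(OCc9ccccc9)cc2O[C@@H]1c1ccc(OCc9ccccc9)c(OCc9ccccc9)c1
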